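A small charge of solid reagent, 0.75 equiv, carried the east run to its end. The scheme on offer has solid reagent dissolving to partner, partner and starting material giving target, and starting material also going to side product by itself.

- east: starting material 0.20 M; solid reagent 0.75 equiv; run made earlier
- flask: starting material 0.20 M; solid reagent 1.50 equiv; time 80 min

east run (percent of the starting material charged)

| time / min | starting material / % | target / % | side product / % |
|---|---|---|---|
| 1.33 | 39.4 | 20.4 | 36.9 |
| 3.00 | 5.7 | 43.9 | 51.9 |
| 6.00 | 1.2 | 47.8 | 52.1 |
| 15.0 | 0 | 47.7 | 52.1 |

(standard deviation of a reading: 1 percentage point)

- solid, in amounts per volume of the solution: solid reagent
- what may be going on: solid reagent <-> partner; starting material -> side product; starting material + partner -> target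
- at the start none of the solid reagent is in solution
- the reaction counts as stopped when no species that holds the starting material changes by six tenths of a point or more over the second half of the time

- the state of affairs at 80 min: stopped, and by what, or still going (for what has run out or reacted, a solid counts together with what of it has only dissolved) (the partner has run out first / all of the starting material has reacted / it is still moving)
- share of the starting material used up at 80 min
- target at 80 min, in percent of the starting material charged
- side product at 80 min, in percent of the starting material charged

In the east run the side product reached 36.9 % by 1.33 min, while the starting material averaged 69.7 %. That reads as a first-order constant k of 0.398 min⁻¹. So τ, the side-loss half-life, the time in which the side step by itself halves the starting material, is 1.74 min.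

But a straight mean over a curved fall is coarse. Taking τ twice as long still leaves 23.0 half-lives in 80 min, against 45.9 as read. So the side step by itself is reckoned to use up the flask's starting material well inside 80 min. The flask's charge of 1.50 equiv also makes starting material the limiting reagent.

The split is harder: the east run held 1.2 % at 6.00 min, so there it is made within 3.45 τ. In the east run, target gained per side product gained reads 0.553 in the first interval and 1.57 in the next, which reads as partner building up over those minutes. More solid might speed that. But the ratio rose by a factor of 2.84 against 3.26 for the mid-times, although target had by then taken 58.5 % of the solid reagent charged in the east run. Within the scatter of these readings, the rise shows no clear slackening as the solid shrinks. The reckoning therefore keeps the east split, target 47.7 % and side product 52.1 %, on the thin ground of one run.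

The forecast, parting from this on the split, says all of the starting material has reacted, 100 % used up, target 57 % and side product 43 %, holding that “Doubling the solid should roughly double the dissolution rate”.

The flask gives: all of the starting material has reacted, with 100 % used up, target 48.2 % and side product 51.8 %.

    solid reagent ⇌ partner, rate k1*(cs1 - [partner]) while solid is left; crystals form when [partner] > cs1 (solubility = 0.150 M, k = 0.00490 s⁻¹)
    starting material → side product (k = 0.00680 s⁻¹)
    starting material + partner → target (k = 0.630 M⁻¹ s⁻¹)

At 3.11 min the flask's starting material has a half-life of 0.53 min by the target step, shorter than the 1.7 min by the side step. Yet half of the side product stands by 0.791 min, inside one τ, while half of the dissolving takes 3.11 min, or 1.79 τ. The flask with 0.080 M of starting material has the same 45.9 τ in its time, and it holds 0 % starting material, with target at 58.9 %.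

The earlier runs and the new flask come from a simulation from invented constants, noise included.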